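Readings and results are simulated from invented constants, and the scatter is random.

| flask | Wu | Ja | temperature | remark | time |
|---|---|---|---|---|---|
| elm | 10 mM | 10 mM | 20 °C | run made earlier |  |
| birch | 5 mM | 10 mM | 31 °C | run made earlier |  |
| alder | 7.5 mM | 10 mM | 20 °C | run made earlier |  |
| grey | 10 mM (fed, over 20 min) | 10.0 mM | 25 °C | all else is in the flask from the start; the feed brings no volume worth counting | 50 min |
| ochre | 10 mM (fed, over 2.0 min) | 10.0 mM | 25 °C | all else is in the flask from the start; the feed brings no volume worth counting | 50 min |
| amber | 10 mM | 10.0 mM (fed, over 20 min) |  | the addition at −5 °C, then warmed to 25 °C; the feed brings no volume worth counting | 50 min |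
| green | 10 mM | 10.0 mM (fed, over 20 min) | 25 °C | all else is in the flask from the start; the feed brings no volume worth counting | 50 min |

| run | time / min | WuWuJa / % | WuJa / % | Wu / % |
|---|---|---|---|---|
| elm | 4.00 | 0 | 2 | 93 |
| elm | 10.0 | 1 | 10 | 86 |
| elm | 20.0 | 2 | 14 | 75 |
| elm | 30.0 | 5 | 21 | 68 |
| birch | 12.0 | 4 | 22 | 71 |
| birch | 25.0 | 6 | 36 | 46 |
| birch | 40.0 | 11 | 45 | 30 |
| birch | 50.0 | 17 | 48 | 25 |
| alder | 6.00 | 0 | 7 | 93 |
| alder | 20.0 | 0 | 16 | 75 |
| alder | 30.0 | 4 | 20 | 68 |
| alder | 50.0 | 10 | 23 | 54 |

(standard deviation of a reading: 1.5 percentage points)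

- a species is counted by the Wu in it: one WuWuJa counts as two
- the analysis behind the earlier runs scatters by 1.5 percentage points, standard deviation

* the flask with the highest amount of WuWuJa, in percent of the Wu charged ("all alike" if they lie within 1.5 percentage points) (grey / ochre / amber / green / all alike)
* final WuWuJa, as a percentage of the Wu charged, in grey
* final WuWuJa, as a percentage of the Wu charged, in ochre
* final WuWuJa, as a percentage of the Wu charged, in amber
* final WuWuJa, as a percentage of the Wu charged, in green

- The constant I start from is the start rate of Wu loss at 10 mM of Ja, as a share of the Wu present per minute; elm and alder read 75% and 75% at 20.0 min from different Wu charges, so I take the loss as first order in Wu, and, since elm, birch and alder share that Ja charge, I merely assume first order in Ja.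
- With equal charges this law leaves a share of Wu of one over one plus start rate times time, so elm gives 0.0167 /min, while birch, with Ja used one for one, gives 0.0369 /min from its 25.0 min reading.
- Between 20 °C and 31 °C the rate climbs 0.346 in powers of ten, and 25 °C lies 0.455 of the way, so I reckon 0.0239 /min there, and the same slope gives 0.002730 /min at −5 °C.
- What slows the rate is the loss of its two partners, so I carry the slowing number, a Damköhler number: start rate times reacting minutes, with a feed costing half its length because its average portion arrives then; for ochre it is 1.17.
- In ochre Wu and Ja each slow the rate by a factor 2.17, so by the end its logarithm has dropped 0.673 and I expect 46.1% of the Wu left.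
- Grey and green get 0.957, and amber, whose cold feed adds 0.0273, gets 0.745; WuJa leads WuWuJa in elm, 10% to 1% at 10.0 min, so I rank ochre first, since its number is the largest, then grey and green level, then amber.
- The forecast names ochre, with grey 13%, ochre 19%, amber 9% and green 15%, on the grounds that “Slow feeds lose reaction time, and the cold addition loses the most”; it parts from me in setting grey and green apart.

    Wu + Ja → WuJa (k = 0.0286 /M/s, Ea = 60.0 kJ/mol)
    Wu + 2 Ja → Ky (k = 1.06 /M²/s, Ea = 44.0 kJ/mol)
    Wu + WuJa → WuWuJa (k = 0.0233 /M/s, Ea = 41.0 kJ/mol)
    (constants at 25 °C)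

- The flasks end with WuWuJa at 16.4% in ochre, 12.9% in grey, 13.8% in green and 9.31% in amber, so ochre stands highest; Wu stands at 45.0% in ochre against 46.1% from 1.17, and at 57.8% in amber against 57.3% from 0.745. In ochre the conversion into Ky has 43% of its turnover up to 50 min behind it at 10.0 min, while WuWuJa reaches 6.69% at 25.0 min and 16.4% at 50.0 min. In amber the cold feed ends at 20.0 min with Wu at 98.3% at 20.0 min and WuWuJa at 0.0324% at 20.0 min, and after warming WuWuJa stands at 0.645% at 25.0 min and 9.31% at 50.0 min.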